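**Retrosynthetic overview** (target numbered C1 = oxirane carbon bearing CH2OBz, C2 = CHOH, C3 = CHOBz, C4=C5, C6 = oxirane CH)
1. The oxirane (C1–O–C6) is made last, by hydroxyl-directed epoxidation of cyclohexadienol 8 on the face of the C2–OH.
2. The trans C2–OH/C3–OBz pair and the C4=C5 alkene come together from a rhodium-catalysed asymmetric SN2' ring opening of 7-oxanorbornadiene 6 by benzoate, which also selects the enantiomer.
3. The carbocycle comes from a [4+2] cycloaddition of furan ester 3 (C2, C1, C6, C5 and the C2 oxygen) with an acetylene equivalent (C3, C4), forming C2–C3 and C4–C5 in one operation.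
4. Enabling feature: C2 (with its oxygen) and C5 lie 1,4 across the cyclohexene ring. Tying the C2 oxygen to C5 gives a 7-oxabicyclo[2.2.1]heptadiene whose O–C2–C1–C6–C5 ring is a 3-substituted furan, with C1=C6 the later oxirane site.
5. Ring order: furan (purchased) → six-membered carbocycle with oxygen bridge (step 2) → bridge opened (step 4) → oxirane (step 5).

Key step: step 2

Assumption: the (R,S)-configured ferrocenyl diphosphine is taken to cleave, in the (1S,4R)-enantiomer of 6, the bridgehead C–O bond that leads to 8; if the sense proves opposite, the (S,R)-ligand is used with no other change.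

**Step 1**
Reactants: 1 furan-3-ylmethanol; 2 benzoyl chloride
Product: 3 furan-3-ylmethyl benzoate
Conditions: BzCl, Et3N, DMAP (cat.), CH2Cl2, 0 °C to rt
Reagents that add atoms: benzoyl chloride (2), O=C(Cl)c1ccccc1
Why: DMAP-catalysed acylation (nucleophilic acyl substitution) of an unhindered primary alcohol; no stereocenter is formed.

**Step 2**
Reactants: 3 furan-3-ylmethyl benzoate; 4 (Z)-1,2-bis(phenylsulfonyl)ethene
Product: 5 rac-[(1R,4S,5R,6S)-5,6-bis(phenylsulfonyl)-7-oxabicyclo[2.2.1]hept-2-en-2-yl]methyl benzoate (5-endo,6-endo)
Conditions: CH2Cl2 (1 M), 25 °C, dark, 24–48 h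
Reagents that add atoms: (Z)-1,2-bis(phenylsulfonyl)ethene (4), O=S(=O)(/C=C\S(=O)(=O)c1ccccc1)c1ccccc1
Why: A concerted, suprafacial–suprafacial normal-demand Diels–Alder reaction joins the furan termini to both alkene carbons at once; the closest known reaction type is the cycloaddition of furans with cis-bis(arylsulfonyl)ethenes used as acetylene equivalents. It closes the six-membered carbocycle (target C1–C6) in an intermolecular [4+2] mode, with the furan oxygen becoming the one-atom bridge of a 7-oxanorbornene, so the later C2–O bond is already in place. The two bridgehead stereocenters are cis by geometric necessity; the two sulfonyl-bearing carbons are cis from the Z-alkene and expected endo (Alder rule), and they are erased in step 3, so an exo,exo isomer would converge. No regioselectivity is needed because the dienophile is symmetrical, so the unsymmetrical 3-substituted furan can give only one constitution. The one requirement, that cycloaddition outruns cycloreversion, is secured by the doubly sulfonyl-activated cis-alkene reacting at room temperature. The adduct is racemic; the enantiomers are differentiated chemically in step 4.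

**Step 3**
Reactants: 5 rac-bis-sulfone adduct
Product: 6 (±)-(7-oxabicyclo[2.2.1]hepta-2,5-dien-2-yl)methyl benzoate
Conditions: 5% Na(Hg), NaH2PO4, THF–MeOH, −20 °C
Reagents that add atoms: none
Why: Julia-type reductive elimination of a vicinal bis-sulfone: electron transfer cleaves one C–S bond and the carbanion expels the neighbouring benzenesulfinate (a far better leaving group than the bridging alkoxide), unveiling the alkene between target C3 and C4 while the bridgehead stereocenters are untouched.

**Step 4**
Reactants: 6 (±)-(7-oxabicyclo[2.2.1]hepta-2,5-dien-2-yl)methyl benzoate; 7 benzoic acid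
Product: 8 [(5R,6R)-5-(benzoyloxy)-6-hydroxycyclohexa-1,3-dien-1-yl]methyl benzoate
Conditions: [Rh(cod)Cl]2 (2.5 mol%), (R)-1-[(S)-2-(diphenylphosphino)ferrocenyl]ethyldi-tert-butylphosphine (6 mol%), BzOH, Et3N, THF, 50 °C; chromatography
Reagents that add atoms: benzoic acid (7), O=C(O)c1ccccc1
Why: Rhodium-catalysed asymmetric ring opening of an oxabicyclic alkene by a carboxylate, run as a regiodivergent resolution: monovalent rhodium on the exo face inserts with retention into one doubly allylic bridgehead C–O bond and benzoate attacks the allyl terminus anti to the metal (SN2'), which sets C3 trans to the C2 hydroxyl and creates the C4=C5 alkene, while the chiral ligand decides which bridgehead bond is cleaved, so that the (1S,4R)-enantiomer gives 8 and the antipode is diverted to a constitutional isomer removed by chromatography (at most half of 6 can become 8).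

**Step 5**
Reactants: 8 [(5R,6R)-5-(benzoyloxy)-6-hydroxycyclohexa-1,3-dien-1-yl]methyl benzoate
Product: 9 [(1S,2S,3R,6R)-3-(benzoyloxy)-2-hydroxy-7-oxabicyclo[4.1.0]hept-4-en-1-yl]methyl benzoate
Conditions: VO(acac)2 (5 mol%), t-BuOOH (decane), CH2Cl2, 0 °C
Reagents that add atoms: tert-butyl hydroperoxide, CC(C)(C)OO
Why: Hydroxyl-directed epoxidation of an allylic alcohol: the vanadium-bound alkoxide delivers the peroxide oxygen to the adjacent trisubstituted C1=C6 alkene on the face of the C2–OH, setting C1 and C6 cis to the hydroxyl and trans to the C3 benzoate, while the conjugated, merely homoallylic C4=C5 alkene should react much more slowly.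

**Compound list**
1 | furan-3-ylmethanol | OCc1ccoc1 | starting material
2 | benzoyl chloride | O=C(Cl)c1ccccc1 | starting material
3 | furan-3-ylmethyl benzoate | O=C(OCc1ccoc1)c1ccccc1 | intermediate
4 | (Z)-1,2-bis(phenylsulfonyl)ethene | O=S(=O)(/C=C\S(=O)(=O)c1ccccc1)c1ccccc1 | starting material
5 | rac-[(1R,4S,5R,6S)-5,6-bis(phenylsulfonyl)-7-oxabicyclo[2.2.1]hept-2-en-2-yl]methyl benzoate (5-endo,6-endo; racemic, one enantiomer drawn) | O=C(OCC1=C[C@H]2[C@@H](S(=O)(=O)c3ccccc3)[C@@H](S(=O)(=O)c3ccccc3)[C@@H]1O2)c1ccccc1 | intermediate
6 | (±)-(7-oxabicyclo[2.2.1]hepta-2,5-dien-2-yl)methyl benzoate (racemic; the productive (1S,4R)-enantiomer drawn) | O=C(OCC1=C[C@H]2C=C[C@@H]1O2)c1ccccc1 | intermediate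
7 | benzoic acid | O=C(O)c1ccccc1 | starting material
8 | [(5R,6R)-5-(benzoyloxy)-6-hydroxycyclohexa-1,3-dien-1-yl]methyl benzoate | O=C(OCC1=CC=C[C@@H](OC(=O)c2ccccc2)[C@@H]1O)c1ccccc1 | intermediate
9 | [(1S,2S,3R,6R)-3-(benzoyloxy)-2-hydroxy-7-oxabicyclo[4.1.0]hept-4-en-1-yl]methyl benzoate | O=C(OC[C@@]12O[C@@H]1C=C[C@@H](OC(=O)c1ccccc1)[C@@H]2O)c1ccccc1 | target

**Totals**
Total step count: 5. Longest linear sequence: 5 steps (from 1).

**Steps most likely to fail**

Step 4. The cyclohexadienol may lose water to an arene under the warm ammonium benzoate conditions, the diene 6 may tie up rhodium as a chelating ligand, and the two bridgehead C–O bonds may be discriminated incompletely. The fallback installs the oxirane before the bridge is opened, so that the opening substrate has one alkene and its product cannot aromatise. Setting out from 5, m-CPBA (NaHCO3, CH2Cl2, reflux) should epoxidise the only alkene on the exo face, the face of the oxygen bridge, to give the epoxy bis-sulfone F1. Na(Hg)/NaH2PO4 as in step 3 then unveils the epoxy alkene F2. The same rhodium-catalysed opening with benzoic acid on F2 should give 9 directly, because the exo oxirane already lies cis to the oxygen that becomes the C2 hydroxyl. As in step 4, only the enantiomer of F2 matched to the ligand is carried to 9. The fallback comes back to the route at 9.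

Step 3. Electron transfer may open the oxygen bridge (carbanion elimination toward the bridgehead) or cleave the allylic benzoate. The fallback uses an acetylene equivalent that is unmasked without a reductant. Setting out from 3, (E)-trimethyl[2-(phenylsulfonyl)ethenyl]silane (toluene, 100 °C, sealed tube) should give the trans-β-silyl sulfone adduct F3 as a mixture of regio- and endo/exo isomers that all converge. Bu4NF (THF, 0 °C) then triggers fluoride-induced β-elimination of the silyl and sulfonyl groups. The fallback comes back to the route at 6.

Step 5. The vanadium system may dehydrogenate the doubly allylic alcohol or also attack the C4=C5 alkene (over-oxidation, loss of site selectivity). The fallback moves stereocontrol from the substrate hydroxyl to the reagent. Setting out from 8, a Shi epoxidation is used (fructose-derived chiral ketone, Oxone, K2CO3 buffer, MeCN–dimethoxymethane–H2O, 0 °C), with the enantiomer of the ketone whose dioxirane attacks the face cis to the hydroxyl. This metal-free electrophilic oxidant prefers the more electron-rich trisubstituted alkene and cannot oxidise the alcohol by a metal-alkoxide pathway. It makes no new intermediate and comes back to the route at 9.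

**Further compounds**
F1 | step 4 | (±)-[6-endo,7-endo-bis(phenylsulfonyl)-3,8-dioxatricyclo[3.2.1.0(2,4)]oct-2-yl]methyl benzoate, exo-oxirane (racemic, one enantiomer drawn) | O=C(OC[C@@]12O[C@@H]1[C@H]3[C@@H](S(=O)(=O)c4ccccc4)[C@@H](S(=O)(=O)c4ccccc4)[C@@H]2O3)c1ccccc1
F2 | step 4 | (±)-(3,8-dioxatricyclo[3.2.1.0(2,4)]oct-6-en-2-yl)methyl benzoate, exo-oxirane (racemic, productive enantiomer drawn) | O=C(OC[C@@]12O[C@@H]1[C@H]3C=C[C@@H]2O3)c1ccccc1
F3 | step 3 | (±)-[5-(phenylsulfonyl)-6-(trimethylsilyl)-7-oxabicyclo[2.2.1]hept-2-en-2-yl]methyl benzoate, trans (one of the converging isomers drawn: 5-endo-sulfonyl, 6-exo-silyl) | O=C(OCC1=C[C@H]2[C@@H](S(=O)(=O)c3ccccc3)[C@H]([Si](C)(C)C)[C@@H]1O2)c1ccccc1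
F0 | step 5 | none | none
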